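(The numbers are made up; the result is computed.)

The ratio I reckoned was the forward rate over the back rate of the coupling step, in which electrophile and nucleophile give acid set free and target, for two flasks that differ in free base.

    2 free base → homo dimer (k1 = 4.09 M⁻¹ min⁻¹)
    crystals ⇌ acid set free, rate k2*(cs2 - [acid set free]) while solid is left; crystals form when [acid set free] > cs2 (cs2 = 9.1 mM, k2 = 1.65 min⁻¹)
    acid set free + free base ⇌ salt of the base (K3 = 14 M⁻¹, k3 = 119 M⁻¹ min⁻¹)
    nucleophile + acid set free ⇌ protonated nucleophile, settled at all times (K4 = 770 M⁻¹)
    electrophile + nucleophile ⇌ acid set free + target (K5 = 13, k5 = 108 M⁻¹ min⁻¹)

| setting | south-west | north-east |
|---|---|---|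
| electrophile | 0.050 M | 0.050 M |
| nucleophile | 0.0750 M | 0.0750 M |
| free base | 0.100 M | 0.130 M |
| time | 8.0 min | 8.0 min |

- amounts and yields of acid set free count crystals too
- a step written with two of one species runs at k times the square of its concentration and takes two of it each time
- given per volume of solution although it is solid: crystals
- run time (south-west): 8.0 min

- part of the electrophile that has reacted at the end, south-west
- part of the electrophile that has reacted at the end, north-east
- what raising the concentration of free base from its lowest to its highest value here does to the part of the electrophile that has reacted (changes below 5 percentage points count as none) (it rises / it falls / no change)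

At the start of south-west and north-east alike the forward rate was 0.405 M min⁻¹. The half-life of the electrophile in south-west by this step, the way back not counted and the other concentrations as charged, was 0.086 min, far shorter than 8.0 min, so I reckoned where the net rate stops rather than when.

Let a and b be the charges of electrophile and nucleophile, s the solubility of the acid, and x the target formed. Protonation and the loss of both reagents slowed the forward rate. With free acid at s, protonation cut it by F = 8.01; loss of electrophile cut it by a/(a−x), and loss of nucleophile by b/(b−x). The back rate meanwhile grew with s times x. Dividing one by the other removes the rate constant and time: ρ = G(a−x)(b−x)/x, where G, the equilibrium constant of the step divided by s and by F, is 178 M⁻¹, a conditional equilibrium constant.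

ρ falls to one at x = 0.0426 M. There the other two factors were 6.78 and 2.32, which brought the forward rate down to 0.00322 M min⁻¹, level with a back rate of 0.00322 M min⁻¹.

That x was more than the 0.0374 M held by solution and protonated nucleophile, a surplus of 0.00519 M. For north-east, I reckoned that dimerisation by itself left 0.0137 M of free base at the end, whose salt at s came to 0.00174 M, less than that surplus. So I expected crystals to stand. G holds no free base, so I committed to 85.2% in both flasks, hence no change.

The forecast gave 85% for south-west, 85.5% for north-east and no change, slightly apart where mine are equal. Its ground was: “The outcome is then set by the near-equilibrated coupling reaction”.

South-west reached 84.7% and north-east 84.7%, a change of 0.0087 percentage points, which counts as no change. With the step from acid set free and free base to salt struck out, south-west stood at 84.6%. I then put the same G to a further flask, like north-east but charged with 0.20 M of electrophile, where the nucleophile is the limiting reagent. Setting ρ to one there gave 35.9% of its electrophile reacted, and that flask ended at 35.6%.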